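The south-west run is the place to start. Its G climbs from 0.9% at 3.00 min to 13.1% at 8.00 min, while the west run, with less D, stands at 4.1% at that last time. With a scatter of 1 percentage point the early reading is weak, but the last one is not. I read this as autocatalysis: G makes more G after an induction period.

all flasks: J 0.20 M
- north: D 1 equiv; Z 0.060 M; run made earlier
- west: D 2 equiv; Z 0.060 M; run made earlier
- south-west: D 2.4 equiv; Z 0.060 M; run made earlier
- larch: D 2.60 equiv; Z 0.0600 M; time 15 min
- maple: D 1.30 equiv; Z 0.0600 M; time 15 min

| run | time / min | G / % |
|---|---|---|
| north | 0.667 | 0.6 |
| north | 1.33 | 0.4 |
| north | 3.00 | 1.0 |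
| north | 8.00 | 1.7 |
| west | 0.667 | 1.3 |
| west | 1.33 | 0.6 |
| west | 3.00 | 2.1 |
| west | 8.00 | 4.1 |
| south-west | 0.667 | 0 |
| south-west | 1.33 | 0 |
| south-west | 3.00 | 0.9 |
| south-west | 8.00 | 13.1 |

(standard deviation of a reading: 1 percentage point)

- a reading or a percentage of G counts all its forms, free or not

- the flask that ends with the higher amount of G, in percent of the J charged, or "neither" when 2 percentage points or less lies between them (larch / maple / neither)
- final G, as a percentage of the J charged, in larch
- final G, as a percentage of the J charged, in maple

Now suppose the growth constant of G is proportional to c_D. Then, with J and Z as charged in these runs, equal products of equivalents and minutes give equal G; this is my supposition, not a reading. So you can call a flask's take-off time the minutes it needs to reach the south-west mark of 13.1%: the south-west equivalents times 8.00 min, divided by its own equivalents. Two times then count, this one and the time given.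

For larch the take-off time is 7.38 min, and larch gets twice that, so I expect it far past the mark. For maple it is 14.8 min, against 15 min, so I expect maple close to the mark.

The forecast names larch, with 85% there and 5% in maple, which it says “should stay on the slow branch”, and its maple figure is lower than my mark.

The flask gives 93.7% in larch and 8.87% in maple.

    D + Z → X (k = 0.0240 L mol⁻¹ s⁻¹)
    J + D → G (k = 1.30 × 10⁻⁵ L mol⁻¹ s⁻¹)
    J + D + G → 2 G (k = 0.220 L² mol⁻² s⁻¹)
    J + G ⇌ Q, settled at all times (K = 2.70 L mol⁻¹)

Larch holds 15.5% of G, its bound form Q counted in, at 7.50 min, beside its take-off time of 7.38 min. Maple, with 14.8 min, ends below the mark, so my expectation for maple came out too high.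

Take a flask like larch but charged with 0.15 M of Z. The scheme spends one D on each Z, so scaling the larch take-off time by D net of Z in the two flasks stretches it to 9.18 min, still shorter than 15 min. That flask gives 77.5% of G.

The readings are simulated from invented constants; scatter was added.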